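## Structural features

The target is assembled from three C6–C3 units. Ring A (4-hydroxyphenyl) sits on C2 and ring B (a 1,2,4-trisubstituted phenol) on C5 of an oxolane (O1, C2–C5) that carries methyl groups on C3 and C4. Ring C (a second 4-hydroxyphenyl) ends a 1-arylpropan-2-yl chain attached to ring B ortho to its hydroxyl and meta to C5.

C2, C3, C4 and C5 are four contiguous stereocentres with all four substituents on one face (2S,3R,4S,5R). This is the least stable arrangement of a 2,5-diaryl-3,4-dimethyloxolane.

The core is pseudo-meso. A mirror plane through O1 and the midpoint of C3–C4 would exchange C2 with C5 and C3 with C4, and only the side chain on ring B breaks it. The absolute configuration of the core therefore means nothing more than which end of the meso-like C3–C4 unit carries ring B.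

The fifth stereocentre (R, the benzylic CH of the side chain) lies four bonds from C5 across ring B. Neither domain can control the other, so each needs its own absolute control.

Both ring C–O bonds are benzylic and para to a phenolic oxygen. They ionise under acid (ring opening, epimerisation to trans isomers) and can be hydrogenolysed. The three phenols must be masked by a group that leaves under neutral conditions.

The real difficulty is tying the absolute sense of a nearly symmetric all-cis tetrad to a remote stereocentre. The key step exploits the meso C3–C4 pair and the local mirror plane through O1: the core is traced back to an achiral meso C6 anhydride whose two enantiotopic carbonyl groups become C2 and C5.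

## Logic of the disconnections

In one sentence: the route is a ligand-controlled mono-arylation of the achiral 2 that breaks its mirror symmetry.

**21 to 20.** The three phenolic O–H bonds are traced back to O–CH2Ph bonds. Free phenols would quench the organometallic steps, and a free para-hydroxyl makes each benzylic ring C–O bond much easier to ionise. One group on all three oxygens allows a single neutral deprotection. The forward step must cleave three aryl benzyl ethers without touching the two benzylic C–O bonds of the ring.

**20 to 18 (through 19).** The C5–H bond is cut. C5 is raised to the ketal level, which removes one stereocentre and lets it be set last, on a ring whose other three substituents already occupy one face. The forward step needs kinetic hydride delivery to the open face and no acid-promoted ring opening afterwards.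

**18 to 9 and 16.** The C5–C(aryl) bond to ring B is cut. This is the most convergent cut and it separates the two stereochemical domains, so each is set by its own catalyst. The forward step needs clean mono-addition of 17 to the carbonyl group of 9 without enolisation at the adjacent methine.

**9 to 7 (through 8).** The acyl C–O1 bond and the C–H bond at the ring A carbinol carbon are cut. This leaves a keto ester with only the two methyl-bearing stereocentres. The forward reduction must give the carbinol configuration that places ring A cis to the neighbouring methyl group, against the Felkin–Anh preference of the substrate, so it has to be reagent-controlled.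

**7 to 6.** The ester O–CH3 bond is cut. The ester exists only so that borane meets a single reducible carbonyl group. The forward step must not epimerise the ketone α-carbon.

**6 to 2 and 3 (key).** The bond between the ketone carbon and ring A is cut. This restores the mirror plane: 6 is chiral with two stereocentres, 2 is achiral. The whole absolute-configuration problem of the core shrinks to the choice between two enantiotopic carbonyl groups, and the cis relation of the methyl groups is already in place. The forward step must select one carbonyl group under catalyst control, stop after one aryl transfer and leave both methine carbons untouched. The inexpensive ring A is used here in excess; the more valuable 16 enters late as the limiting partner.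

**2 to 1.** The two methine C–H bonds are cut. A syn hydrogenation of a cyclic tetrasubstituted alkene can only give the cis, meso product, so no reagent control is needed.

**16 to 15.** The two C–H bonds of the side chain (benzylic CH and CH2) are cut. The stereocentre is purely hydrocarbon and has no handle for auxiliary chemistry. A trisubstituted 1,2-diarylpropene is the substrate class for which iridium N,P-ligand hydrogenation is most reliable. The forward step needs a geometrically pure (E)-alkene.

**15 to 12 and 13.** The vinyl–ring C bond and the vinyl–CH3 bond are cut. A syn methylmetalation of a terminal alkyne followed by cross-coupling with retention fixes the alkene geometry by mechanism. The forward step needs regioselective methyl delivery to the internal carbon and coupling at C–I in the presence of C–Br.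

**12 to 11 to 10.** The alkyne carbon and the benzyl group are removed in turn, which leads back to a commercial salicylaldehyde.

## Other disconnections considered

Alternative 1: All four ring C–H bonds (C2–H to C5–H) are cut to give the furan 2-[4-(benzyloxy)phenyl]-5-{4-(benzyloxy)-3-[(2R)-1-[4-(benzyloxy)phenyl]propan-2-yl]phenyl}-3,4-dimethylfuran A1. The forward key step would be a heterogeneous syn hydrogenation that writes all four stereocentres at once. This is the first plan that comes to mind, because an all-cis oxolane is the signature of a furan hydrogenation and A1 would be only about three steps away. It is not chosen because the two faces of A1 differ only through the side-chain stereocentre, four bonds from the ring. Hydrogen would be expected to add to both faces at nearly the same rate, giving the (2S,3R,4S,5R) and (2R,3S,4R,5S) cores as two diastereomers. No chiral catalyst can be expected to distinguish two aryl groups that differ in one meta substituent. The plan would set the relative but not the absolute configuration.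

Alternative 2: The C2–C3 bond is cut by an Evans syn-aldol reaction of 4-(benzyloxy)benzaldehyde with an N-propionyl oxazolidinone, giving (4S)-4-benzyl-3-[(2S,3S)-3-[4-(benzyloxy)phenyl]-3-hydroxy-2-methylpropanoyl]-1,3-oxazolidin-2-one A2. This would be followed by one-carbon homologation, lactonisation, α-methylation, addition of 17 and hemiketal reduction. The aldol fixes C2 and C3 reliably, but C4 arrives last by enolate methylation, which should occur trans to the C3 methyl group for steric reasons. The cis C3/C4 relation would then need an extra deprotonation and kinetic protonation. The sequence would need roughly twice as many steps to reach 9 and a stoichiometric auxiliary. In the chosen plan the cis pair costs one hydrogenation and the absolute sense one catalytic step.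

Alternative 3: The C2–C3 and C4–C5 bonds are cut together in a three-component carbonyl-ylide cycloaddition. An aryldiazomethane carrying ring B, 4-(benzyloxy)benzaldehyde and dimethyl maleate would combine under Rh2(OAc)4 to give dimethyl (2S,3R,4S,5R)-2-[4-(benzyloxy)phenyl]-5-{4-(benzyloxy)-3-[(2R)-1-[4-(benzyloxy)phenyl]propan-2-yl]phenyl}oxolane-3,4-dicarboxylate A3. Both esters would then be reduced to methyl groups. The idea is attractive because three components meet around the core in one operation. It is not chosen for three reasons. The two termini of the ylide differ only in a remote meta substituent, so the dipolarophile should add in both orientations and give both enantiomeric cores, the same failure as in alternative 1. The endo approach needed for the all-cis isomer is not secured by anything in the substrates. Turning two esters into two methyl groups would add about four redox steps on an acid-sensitive ring.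

Key step: step 2

Assumption: the senses of induction in steps 2 and 8 are assigned by analogy with the parent substrates of each catalyst class; should one prove opposite, the mirror-image ligand is used and nothing else changes.

## Route

Step 1
Reactants: 1 2,3-dimethylmaleic anhydride (3,4-dimethylfuran-2,5-dione)
Product: 2 meso-2,3-dimethylsuccinic anhydride, (3R,4S)-3,4-dimethyloxolane-2,5-dione
Conditions: H2 (4 bar), 10% Pd/C, EtOAc, 25 °C
Reagents that add atoms: none
Why: Heterogeneous syn hydrogenation of the cyclic tetrasubstituted alkene delivers both hydrogens to one face, so the two methyl groups must end up cis; the product is achiral (meso) and needs no stereocontrol by a reagent.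

Step 2
Reactants: 2 meso-2,3-dimethylsuccinic anhydride; 3 1-(benzyloxy)-4-bromobenzene
Product: 6 (2S,3R)-4-[4-(benzyloxy)phenyl]-2,3-dimethyl-4-oxobutanoic acid, via aryllithium 4 (not isolated), via arylzinc triflate 5 (not isolated)
Conditions: 3, n-BuLi, THF, −78 °C; Zn(OTf)2, −78 → 23 °C; then 2, [Rh(cod)Cl]2 (4 mol%), (R,R)-TADDOL-derived N,N-dimethylphosphoramidite (10 mol%), THF, 50 °C; 1 M HCl work-up
Reagents that add atoms: none
Why: Aryl transfer from zinc to the rhodium–phosphoramidite complex (monovalent rhodium) gives an arylrhodium species, which inserts into one of the two enantiotopic C(acyl)–O bonds of 2 to give an acyl(aryl)rhodium carboxylate (trivalent rhodium); reductive elimination forms the aryl–ketone bond and releases the zinc carboxylate of 6. The closest known reaction type is the enantioselective rhodium-catalysed cross-coupling of cyclic meso anhydrides, 2,3-dimethylsuccinic anhydride among them, with arylzinc reagents made in situ from aryl bromides, so a known desymmetrisation is applied to a new aryl group. No ring is closed; the five-membered anhydride is opened. No stereocentre is created: C2 and C3 of 6 are the two cis methine carbons of 2, and the chiral ligand only decides which carbonyl group is arylated, the one next to the (R)-configured carbon being required. That single choice fixes the absolute configuration of what become C3 and C4 of the oxolane and marks the end that will carry ring A. The step needs enantiotopic-group selectivity (from the ligand), mono-arylation (the carboxylate formed deactivates the second carbonyl group and the arylzinc does not add to the ketone) and configurational integrity at the ketone α-carbon (no base stronger than a zinc carboxylate is present and the work-up is acidic). The enantiomeric purity should be upgradable by crystallisation of 6 or of an amine salt.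

Step 3
Reactants: 6 (2S,3R)-4-[4-(benzyloxy)phenyl]-2,3-dimethyl-4-oxobutanoic acid
Product: 7 methyl (2S,3R)-4-[4-(benzyloxy)phenyl]-2,3-dimethyl-4-oxobutanoate
Conditions: TMSCHN2, toluene/MeOH (4:1), 0 °C
Reagents that add atoms: (trimethylsilyl)diazomethane, C[Si](C)(C)C=[N+]=[N-]
Why: O-Methylation of the carboxylic acid by the diazoalkane proceeds without base, so the ketone α-centre should not epimerise; the ester ensures that borane in step 4 meets only the ketone.

Step 4
Reactants: 7 methyl (2S,3R)-4-[4-(benzyloxy)phenyl]-2,3-dimethyl-4-oxobutanoate
Product: 9 (3S,4R,5S)-5-[4-(benzyloxy)phenyl]-3,4-dimethyloxolan-2-one, via hydroxy ester 8 (not isolated)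
Conditions: 2-methyl-CBS-oxazaborolidine (20 mol%) of the enantiomeric series that gives 8, BH3·SMe2, THF, −20 °C; MeOH quench; then PPTS (10 mol%), toluene, 50 °C
Reagents that add atoms: none
Why: Corey–Bakshi–Shibata reduction of the aryl ketone; the catalyst treats the aryl group as the large substituent and the chosen enantiomer should give the (4S)-carbinol, which is the anti-Felkin isomer, so the selectivity rests on the reagent. The hydroxy ester 8 then lactonises by acyl substitution, with retention at the carbinol carbon, to the all-cis lactone; the weak acid is chosen so that the p-alkoxybenzylic C–O bond does not ionise.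

Step 5
Reactants: 10 5-bromo-2-hydroxybenzaldehyde
Product: 11 2-(benzyloxy)-5-bromobenzaldehyde
Conditions: BnBr, K2CO3, DMF, 25 °C
Reagents that add atoms: benzyl bromide, BrCc1ccccc1
Why: Williamson ether synthesis on the acidic ortho-formyl phenol; the bromine para to oxygen is the later lithiation site.

Step 6
Reactants: 11 2-(benzyloxy)-5-bromobenzaldehyde
Product: 12 1-(benzyloxy)-4-bromo-2-ethynylbenzene
Conditions: dimethyl (1-diazo-2-oxopropyl)phosphonate, K2CO3, MeOH, 0 → 25 °C
Reagents that add atoms: dimethyl (1-diazo-2-oxopropyl)phosphonate, CC(=O)C(=[N+]=[N-])P(=O)(OC)OC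
Why: Seyferth–Gilbert homologation in the Ohira–Bestmann variant converts the non-enolisable aryl aldehyde into the terminal alkyne under mild base; aryl bromide and benzyl ether are inert.

Step 7
Reactants: 12 1-(benzyloxy)-4-bromo-2-ethynylbenzene; 13 1-(benzyloxy)-4-iodobenzene
Product: 15 1-(benzyloxy)-4-bromo-2-[(1E)-1-[4-(benzyloxy)phenyl]prop-1-en-2-yl]benzene, via alkenylalane 14 (not isolated)
Conditions: Me3Al, Cp2ZrCl2 (25 mol%), ClCH2CH2Cl, 23 °C; then 13, Pd(PPh3)4 (5 mol%), ZnCl2, THF, 23 °C
Reagents that add atoms: trimethylaluminium, C[Al](C)C
Why: Zirconium-catalysed syn methylalumination of the terminal alkyne places the methyl group on the internal carbon and aluminium on the terminal carbon; the Negishi coupling of 14 proceeds with retention, so only the (E)-alkene can form. Zerovalent palladium inserts into the C–I bond of 13 much faster than into the C–Br bond of ring B.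

Step 8
Reactants: 15 1-(benzyloxy)-4-bromo-2-[(1E)-1-[4-(benzyloxy)phenyl]prop-1-en-2-yl]benzene
Product: 16 1-(benzyloxy)-4-bromo-2-[(2R)-1-[4-(benzyloxy)phenyl]propan-2-yl]benzene
Conditions: [Ir(cod)(L)]BArF (1 mol%; L = (S)-4-tert-butyl-2-[2-(di-o-tolylphosphanyl)phenyl]-4,5-dihydrooxazole), H2 (50 bar), CH2Cl2, 25 °C
Reagents that add atoms: none
Why: Iridium N,P-ligand asymmetric hydrogenation of an unfunctionalised trisubstituted (E)-1,2-diarylpropene, the standard substrate class for this catalyst; the (S)-ligand should give the (R)-product by analogy with (E)-1,2-diphenylpropene. The homogeneous catalyst leaves the aryl bromide and the benzyl ethers untouched.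

Step 9
Reactants: 16 1-(benzyloxy)-4-bromo-2-[(2R)-1-[4-(benzyloxy)phenyl]propan-2-yl]benzene; 9 (3S,4R,5S)-5-[4-(benzyloxy)phenyl]-3,4-dimethyloxolan-2-one
Product: 18 (3S,4R,5S)-5-[4-(benzyloxy)phenyl]-2-{4-(benzyloxy)-3-[(2R)-1-[4-(benzyloxy)phenyl]propan-2-yl]phenyl}-3,4-dimethyloxolan-2-ol (both C2 epimers), via aryllithium 17 (not isolated)
Conditions: 16, n-BuLi, THF, −78 °C; then 9, −78 °C; aq. NH4Cl
Reagents that add atoms: none
Why: Bromine–lithium exchange followed by 1,2-addition to the lactone; the tetrahedral lithium alkoxide persists at −78 °C and so prevents a second addition, and gives the hemiketal (in equilibrium with the open hydroxy ketone) on work-up. The three existing ring stereocentres are not touched and the configuration at C2 is irrelevant because it is erased in step 10.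

Step 10
Reactants: 18 (3S,4R,5S)-5-[4-(benzyloxy)phenyl]-2-{4-(benzyloxy)-3-[(2R)-1-[4-(benzyloxy)phenyl]propan-2-yl]phenyl}-3,4-dimethyloxolan-2-ol
Product: 20 (2S,3R,4S,5R)-2-[4-(benzyloxy)phenyl]-5-{4-(benzyloxy)-3-[(2R)-1-[4-(benzyloxy)phenyl]propan-2-yl]phenyl}-3,4-dimethyloxolane, via oxocarbenium ion 19 (not isolated)
Conditions: Et3SiH, BF3·OEt2, CH2Cl2, −78 °C; Et3N then aq. NaHCO3 at −78 °C
Reagents that add atoms: none
Why: Reductive deoxygenation of a cyclic hemiketal: the Lewis acid ionises 18 to the planar 2-aryl oxocarbenium ion 19, and the silane delivers hydride to the face opposite the adjacent methyl group, the second methyl group and ring A, all of which sit on the other face. The new hydrogen is therefore trans to them and ring B cis, giving the all-cis (5R) product under kinetic control; the cold basic quench is meant to stop acid-promoted ring opening of the product.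

Step 11
Reactants: 20 (2S,3R,4S,5R)-2-[4-(benzyloxy)phenyl]-5-{4-(benzyloxy)-3-[(2R)-1-[4-(benzyloxy)phenyl]propan-2-yl]phenyl}-3,4-dimethyloxolane
Product: 21 4-[(2S,3R,4S,5R)-5-{4-hydroxy-3-[(2R)-1-(4-hydroxyphenyl)propan-2-yl]phenyl}-3,4-dimethyloxolan-2-yl]phenol
Conditions: H2 (1 bar), 10% Pd/C, EtOAc, 25 °C
Reagents that add atoms: none
Why: Hydrogenolysis of three aryl benzyl ethers, which should be much faster than cleavage of the dialkyl benzylic C–O bonds of the ring in a neutral aprotic solvent; the reaction is to be stopped once three equivalents of hydrogen are taken up. No stereocentre is involved.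

## Compound list

1 | 2,3-dimethylmaleic anhydride (3,4-dimethylfuran-2,5-dione) | CC1=C(C)C(=O)OC1=O | starting material
2 | meso-2,3-dimethylsuccinic anhydride, (3R,4S)-3,4-dimethyloxolane-2,5-dione | C[C@@H]1[C@H](C)C(=O)OC1=O | intermediate
3 | 1-(benzyloxy)-4-bromobenzene | Brc1ccc(OCc2ccccc2)cc1 | starting material
4 | [4-(benzyloxy)phenyl]lithium | [Li]c1ccc(OCc2ccccc2)cc1 | intermediate
5 | [4-(benzyloxy)phenyl]zinc trifluoromethanesulfonate | FC(F)(F)S(=O)(=O)O[Zn]c1ccc(OCc2ccccc2)cc1 | intermediate
6 | (2S,3R)-4-[4-(benzyloxy)phenyl]-2,3-dimethyl-4-oxobutanoic acid | C[C@@H](C(=O)c1ccc(OCc2ccccc2)cc1)[C@H](C)C(O)=O | intermediate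
7 | methyl (2S,3R)-4-[4-(benzyloxy)phenyl]-2,3-dimethyl-4-oxobutanoate | C[C@@H](C(=O)c1ccc(OCc2ccccc2)cc1)[C@H](C)C(=O)OC | intermediate
8 | methyl (2S,3R,4S)-4-[4-(benzyloxy)phenyl]-4-hydroxy-2,3-dimethylbutanoate | C[C@@H]([C@H](O)c1ccc(OCc2ccccc2)cc1)[C@H](C)C(=O)OC | intermediate
9 | (3S,4R,5S)-5-[4-(benzyloxy)phenyl]-3,4-dimethyloxolan-2-one | C[C@@H]1[C@H](C)C(=O)O[C@@H]1c1ccc(OCc2ccccc2)cc1 | intermediate
10 | 5-bromo-2-hydroxybenzaldehyde | O=Cc1cc(Br)ccc1O | starting material
11 | 2-(benzyloxy)-5-bromobenzaldehyde | O=Cc1cc(Br)ccc1OCc1ccccc1 | intermediate
12 | 1-(benzyloxy)-4-bromo-2-ethynylbenzene | C#Cc1cc(Br)ccc1OCc1ccccc1 | intermediate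
13 | 1-(benzyloxy)-4-iodobenzene | Ic1ccc(OCc2ccccc2)cc1 | starting material
14 | {(1E)-2-[2-(benzyloxy)-5-bromophenyl]prop-1-en-1-yl}dimethylaluminium | C[Al](C)/C=C(\C)c1cc(Br)ccc1OCc1ccccc1 | intermediate
15 | 1-(benzyloxy)-4-bromo-2-[(1E)-1-[4-(benzyloxy)phenyl]prop-1-en-2-yl]benzene | C/C(=C\c1ccc(OCc2ccccc2)cc1)c1cc(Br)ccc1OCc1ccccc1 | intermediate
16 | 1-(benzyloxy)-4-bromo-2-[(2R)-1-[4-(benzyloxy)phenyl]propan-2-yl]benzene | Brc1ccc(OCc2ccccc2)c([C@H](C)Cc2ccc(OCc3ccccc3)cc2)c1 | intermediate
17 | {4-(benzyloxy)-3-[(2R)-1-[4-(benzyloxy)phenyl]propan-2-yl]phenyl}lithium | [Li]c1ccc(OCc2ccccc2)c([C@H](C)Cc2ccc(OCc3ccccc3)cc2)c1 | intermediate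
18 | (3S,4R,5S)-5-[4-(benzyloxy)phenyl]-2-{4-(benzyloxy)-3-[(2R)-1-[4-(benzyloxy)phenyl]propan-2-yl]phenyl}-3,4-dimethyloxolan-2-ol (both C2 epimers) | C[C@@H]1[C@H](C)C(O)(c2ccc(OCc3ccccc3)c([C@H](C)Cc3ccc(OCc4ccccc4)cc3)c2)O[C@@H]1c1ccc(OCc2ccccc2)cc1 | intermediate
19 | (2S,3R,4S)-2-[4-(benzyloxy)phenyl]-5-{4-(benzyloxy)-3-[(2R)-1-[4-(benzyloxy)phenyl]propan-2-yl]phenyl}-3,4-dimethyl-3,4-dihydro-2H-furan-1-ium | C[C@@H]1[C@H](C)C(c2ccc(OCc3ccccc3)c([C@H](C)Cc3ccc(OCc4ccccc4)cc3)c2)=[O+][C@@H]1c1ccc(OCc2ccccc2)cc1 | intermediate
20 | (2S,3R,4S,5R)-2-[4-(benzyloxy)phenyl]-5-{4-(benzyloxy)-3-[(2R)-1-[4-(benzyloxy)phenyl]propan-2-yl]phenyl}-3,4-dimethyloxolane | C[C@@H]1[C@H](C)[C@H](c2ccc(OCc3ccccc3)c([C@H](C)Cc3ccc(OCc4ccccc4)cc3)c2)O[C@@H]1c1ccc(OCc2ccccc2)cc1 | intermediate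
21 | 4-[(2S,3R,4S,5R)-5-{4-hydroxy-3-[(2R)-1-(4-hydroxyphenyl)propan-2-yl]phenyl}-3,4-dimethyloxolan-2-yl]phenol | C[C@@H]1[C@H](C)[C@H](c2ccc(O)c([C@H](C)Cc3ccc(O)cc3)c2)O[C@@H]1c1ccc(O)cc1 | target

## Step count and least certain steps

Total step count: 11. Longest linear sequence: 7 steps (1, 2, 3, 4, 9, 10, 11; the branch 5, 6, 7, 8 followed by 9, 10, 11 is equally long).

**Step 2 (key step).** The most likely failure is incomplete discrimination between the two enantiotopic carbonyl groups, or slow turnover with the electron-rich arylzinc so that an uncatalysed, unselective ring opening competes. The ligand has to tell apart two ends that differ only in the sense of two methyl-bearing carbons. The fallback sets out from 2 and comes back at 7. Ring opening of 2 with methanol in the presence of quinidine (or quinine, whichever pseudo-enantiomer gives the required sense) in toluene at −55 °C, an alkaloid-mediated desymmetrising alcoholysis, would give the half-ester (2R,3S)-4-methoxy-2,3-dimethyl-4-oxobutanoic acid F1. Oxalyl chloride with a trace of DMF in CH2Cl2 would convert it into methyl (2S,3R)-4-chloro-2,3-dimethyl-4-oxobutanoate F2. A Pd(PPh3)4-catalysed acylation of arylzinc 5 (made from 3 as in step 2) with F2 in THF at 0 °C, a Negishi ketone synthesis, would give 7 directly, so that step 3 falls away.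

**Step 4.** The most likely failure is erosion of diastereofacial selectivity, because the Felkin–Anh preference of the α-methyl ketone opposes the catalyst and the alkyl side of the ketone is branched. A second risk is partial ionisation at the p-alkoxybenzylic carbinol during lactonisation. The fallback sets out from 7 and comes back at 9, and uses the substrate bias instead of fighting it. LiBH(s-Bu)3 (L-Selectride) in THF at −78 °C should reduce 7 under Felkin–Anh control to the (4R)-alkoxide, which closes to (3S,4R,5R)-5-[4-(benzyloxy)phenyl]-3,4-dimethyloxolan-2-one F3. LiOH in THF/H2O, then careful acidification to pH 5 at 0 °C, would give (2S,3R,4R)-4-[4-(benzyloxy)phenyl]-4-hydroxy-2,3-dimethylbutanoic acid F4. A Mitsunobu lactonisation (PPh3, diisopropyl azodicarboxylate, THF, 0 °C), in which the carboxylate displaces the activated benzylic oxygen with inversion, would then give 9.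

**Step 10.** The most likely failure is loss of configuration by E1 deprotonation of the oxocarbenium ion at the adjacent methine (enol ether formation and re-protonation), or by Lewis-acid-promoted reopening of the all-cis product at a benzylic C–O bond with reclosure to a trans isomer. Both are driven by the strain of four cis substituents. The fallback sets out from 18 and comes back at 21, and replaces hydride delivery by hydrogen delivery to an alkene. PPTS (cat.) with 4 Å molecular sieves in toluene at 60 °C should dehydrate 18 to the cyclic enol ether (2S,3R)-2-[4-(benzyloxy)phenyl]-5-{4-(benzyloxy)-3-[(2R)-1-[4-(benzyloxy)phenyl]propan-2-yl]phenyl}-3,4-dimethyl-2,3-dihydrofuran F5. Hydrogenation over 10% Pd/C in EtOAc should add hydrogen syn to the C4=C5 bond from the face opposite ring A and the C3 methyl group and cleave the three benzyl ethers in the same operation, giving 21 and merging steps 10 and 11.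

**Step 8.** The most likely failure is slow turnover and poor facial discrimination, because the ortho-benzyloxy group twists ring B out of the alkene plane and may compete for the iridium centre. The fallback sets out from 12 and comes back at 16, and moves the stereo-determining event to a less hindered 1,1-disubstituted alkene. Methylalumination of 12 as in step 7 to 14, quenched with dilute HCl instead of being coupled, would give 1-(benzyloxy)-4-bromo-2-(prop-1-en-2-yl)benzene F6. A cobalt-catalysed enantioselective hydroboration with pinacolborane (CoCl2 complex of a chiral iminopyridine–oxazoline ligand, NaBHEt3 as activator, THF, 25 °C) would give 2-{(2R)-2-[2-(benzyloxy)-5-bromophenyl]propyl}-4,4,5,5-tetramethyl-1,3,2-dioxaborolane F7. A Suzuki–Miyaura coupling of this primary alkylboronate with 13 (Pd(OAc)2, RuPhos, K3PO4, toluene/H2O, 80 °C), selective for the C–I bond, would give 16.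

## Further compounds

F1 | step 2 | (2R,3S)-4-methoxy-2,3-dimethyl-4-oxobutanoic acid | C[C@@H](C(O)=O)[C@H](C)C(=O)OC
F2 | step 2 | methyl (2S,3R)-4-chloro-2,3-dimethyl-4-oxobutanoate | C[C@@H](C(Cl)=O)[C@H](C)C(=O)OC
F3 | step 4 | (3S,4R,5R)-5-[4-(benzyloxy)phenyl]-3,4-dimethyloxolan-2-one | C[C@@H]1[C@H](C)C(=O)O[C@H]1c1ccc(OCc2ccccc2)cc1
F4 | step 4 | (2S,3R,4R)-4-[4-(benzyloxy)phenyl]-4-hydroxy-2,3-dimethylbutanoic acid | C[C@@H]([C@@H](O)c1ccc(OCc2ccccc2)cc1)[C@H](C)C(O)=O
F5 | step 10 | (2S,3R)-2-[4-(benzyloxy)phenyl]-5-{4-(benzyloxy)-3-[(2R)-1-[4-(benzyloxy)phenyl]propan-2-yl]phenyl}-3,4-dimethyl-2,3-dihydrofuran | C[C@@H]1C(C)=C(c2ccc(OCc3ccccc3)c([C@H](C)Cc3ccc(OCc4ccccc4)cc3)c2)O[C@@H]1c1ccc(OCc2ccccc2)cc1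
F6 | step 8 | 1-(benzyloxy)-4-bromo-2-(prop-1-en-2-yl)benzene | C=C(C)c1cc(Br)ccc1OCc1ccccc1
F7 | step 8 | 2-{(2R)-2-[2-(benzyloxy)-5-bromophenyl]propyl}-4,4,5,5-tetramethyl-1,3,2-dioxaborolane | C[C@H](CB1OC(C)(C)C(C)(C)O1)c1cc(Br)ccc1OCc1ccccc1
A1 | alternative 1 | 2-[4-(benzyloxy)phenyl]-5-{4-(benzyloxy)-3-[(2R)-1-[4-(benzyloxy)phenyl]propan-2-yl]phenyl}-3,4-dimethylfuran | Cc1c(C)c(-c2ccc(OCc3ccccc3)c([C@H](C)Cc3ccc(OCc4ccccc4)cc3)c2)oc1-c1ccc(OCc2ccccc2)cc1
A2 | alternative 2 | (4S)-4-benzyl-3-[(2S,3S)-3-[4-(benzyloxy)phenyl]-3-hydroxy-2-methylpropanoyl]-1,3-oxazolidin-2-one | C[C@@H]([C@H](O)c1ccc(OCc2ccccc2)cc1)C(=O)N1C(=O)OC[C@@H]1Cc1ccccc1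
A3 | alternative 3 | dimethyl (2S,3R,4S,5R)-2-[4-(benzyloxy)phenyl]-5-{4-(benzyloxy)-3-[(2R)-1-[4-(benzyloxy)phenyl]propan-2-yl]phenyl}oxolane-3,4-dicarboxylate | COC(=O)[C@@H]1[C@H](C(=O)OC)[C@H](c2ccc(OCc3ccccc3)c([C@H](C)Cc3ccc(OCc4ccccc4)cc3)c2)O[C@@H]1c1ccc(OCc2ccccc2)cc1
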